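All runs come from a simulation for substances that don't exist; noise was put on by code.

Late in the birch run, with electrophile at 0.14 M and nucleophile at 0.72 M, product gains 0.00333 min⁻¹ of the charge, against 0.0150 min⁻¹ over the first 8.00 min, a slowing by a factor 4.50.

in all of them: electrophile 0.14 M

| charge | nucleophile | remark | time |
|---|---|---|---|
| alder | 0.11 M | run made earlier |  |
| birch | 0.72 M | run made earlier |  |
| Sunday's | 0.620 M |  | 1.0 h |
| Friday's | 0.150 M |  | 1.0 h |
| Saturday's | 0.310 M |  | 1.0 h |

- alder (time / min: electrophile / %, product / %): 2.50: 97, 3; 5.00: 97, 1; 8.00: 98, 2; 15.0: 95, 3; 30.0: 97, 9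
- birch (time / min: electrophile / %, product / %): 2.50: 99, 1; 5.00: 94, 7; 8.00: 88, 12; 15.0: 84, 19; 30.0: 76, 24

(readings scatter by 2 percentage points)



1. part of the electrophile that has reacted at the end, Sunday's
2. part of the electrophile that has reacted at the end, Friday's
3. part of the electrophile that has reacted at the end, Saturday's
4. what raising the concentration of nucleophile from its lowest to its highest value here does to the part of the electrophile that has reacted (changes below 5 percentage points count as none) (it falls / it rises / no change)

The electrophile left at 30.0 min, 76%, accounts for a factor of 1.32 of that slowing, so a factor 3.42 remains. Making product has used 4.67% of birch's nucleophile. Yet birch makes 2.67 times alder's product on 6.55 times its nucleophile. This reckoning, which is not the forecast's, therefore assumes that nucleophile fails at a rate second order in itself. The electrophile then falls pseudo-first-order, with a rate fading as 1/(1 + t/τ). Here τ is the brake time, the time by which the brake has halved the rate, and it scales as 1/c(nucleophile).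

Birch's last reading gives a first τ of 18.3 min with no fading counted. Put back in, that gives 18.8 min. Friday's brake time is then 90.5 min, and over 1.0 h the mean rate keeps a factor 0.767 of the start rate. Sunday's, with 21.9 min, keeps 0.481. The reckoning commits to 13.4% for Friday's, 21.7% for Saturday's and 31.1% for Sunday's.

The forecast says 6%, 12.5% and 23%, that it rises, and calls the outcome “roughly proportional to nucleophile at low concentration”. It stands below this reckoning on Friday's.

The flasks give 12.9% on Friday's, 19.9% on Saturday's and 27.7% on Sunday's; with more nucleophile it rises, by 15 percentage points.

    nucleophile + acid set free ⇌ protonated nucleophile, settled at all times (K = 810 L mol⁻¹)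
    electrophile + nucleophile → acid set free + product (k = 4.60 × 10⁻⁴ L mol⁻¹ s⁻¹)
    2 nucleophile → homo dimer (k = 0.00120 L mol⁻¹ s⁻¹)

On Friday's the forecast gave 6% and the flask 12.9%, where the brake time gave 13.4%. The same reckoning goes to a neighbour, Friday's flask with 0.26 M of nucleophile. Its brake time is 52.2 min, and its mean rate keeps a factor 0.666 of the start rate, so 19.5% of its electrophile should react. That neighbour flask gives 18.1%.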